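## Retrosynthetic overview

1. The exocyclic methylene is installed last, by Horner–Wadsworth–Emmons methylenation of an α-phosphono lactone.
2. The ten-membered ring comes from a Criegee-type 1,2-shift (carbon to oxygen) of the ring-fusion bond C3–C8 in a 6–6 bicycle carrying a C8 peroxide. The peroxide is made from the C8=C9 alkene and O2, and the shift gives C8=O and C3–OH with retention at C3.
3. Ring B (C8=C9) is closed by ring-closing metathesis of a methylidene/vinyl diene. The C2 oxygen comes from ketone reduction inside ring B, followed by esterification with (R)-2-methylbutanoic acid.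
4. The C2–C3 bond is made by an acylative Hosomi–Sakurai union of a ring-A allylsilane (from 2-methylcyclohexanone by asymmetric deprotonation) with a lactone acid chloride (from (S)-5-(hydroxymethyl)furan-2(5H)-one by vinyl 1,4-addition and phosphonylation).
5. Ring order: the γ-lactone (chiral pool) and ring A (commercial) are in hand, ring B is closed third, and the ten-membered ring is formed last by expansion.

Locants: atoms are numbered as in the ten-membered ring of the target. C1 is the lactone O–CH, C2 the acyloxy CH, C3 the C(CH3)OH carbon, C4–C6 the CH2 groups, C7 the CHCH3 carbon, C8 the ketone, C9 the CH2, C10 the ring-fusion CH, C11 the lactone α-carbon, C12 the lactone C=O, C13 the =CH2. Ring A is C3–C8; ring B is C8, C9, C10, C1, C2, C3.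

The route is written for the bis(1-phenylethyl)amide enantiomer that removes the proton on the S-configured α-carbon of the meso ketone, giving the R-enolate. The sense is checked by the rotation of the allylsilane.

## Route

Step 1
Reactants: 1 2-methylcyclohexanone
Product: 2 cis-2,6-dimethylcyclohexanone (meso)
Conditions: LiN(i-Pr)2 (1.05 equiv), THF, −78 °C; MeI, −78 to 0 °C; then NaOMe (cat.), MeOH, 25 °C
Reagents that add atoms: iodomethane, CI
Why: Kinetic deprotonation at the less substituted α-carbon and SN2 methylation (enolate alkylation), then base equilibration through the enolate to the diequatorial meso cis isomer (about 9:1; residual trans material is removed as diastereomers after step 5).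

Step 2
Reactants: 2 cis-2,6-dimethylcyclohexanone
Product: 5 (R)-[(2,6-dimethylcyclohex-1-en-1-yl)methyl]trimethylsilane, via lithium enolate 3 (not isolated), via enol phosphate 4 (not isolated)
Conditions: C2-symmetric [PhCH(CH3)]2NLi (the enantiomer that delivers the R-enolate; from the amine and n-BuLi), LiCl, THF, −78 °C; ClP(O)(OEt)2, −78 to 0 °C; 1 M HCl wash; Me3SiCH2MgCl, Ni(acac)2 (5 mol %), THF, 25 °C
Reagents that add atoms: (trimethylsilyl)methylmagnesium chloride, C[Si](C)(C)C[Mg]Cl
Why: Enantiotopos-selective deprotonation of the meso ketone by the C2-symmetric chiral lithium amide leaves the C7 stereocentre (R), O-phosphorylation fixes the enolate regiochemistry, and nickel-catalysed Kumada coupling of the enol phosphate gives the allylsilane.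

Step 3
Reactants: 6 (S)-5-(hydroxymethyl)furan-2(5H)-one
Product: 10 diethyl [(3S,4R,5S)-5-(hydroxymethyl)-2-oxo-4-vinyloxolan-3-yl]phosphonate, via silyl ether 7 (not isolated), via magnesium enolate 8 (not isolated), via phosphonite 9 (not isolated)
Conditions: (Me3Si)2NH, Me3SiCl (1 mol %), CH2Cl2, 25 °C, evaporate; CH2=CHMgBr, CuBr·SMe2 (15 mol %), THF, −78 °C; ClP(OEt)2, −78 to 0 °C; 30% aq. H2O2, 0 °C; then 1 M HCl
Reagents that add atoms: vinylmagnesium bromide, C=C[Mg]Br; diethyl chlorophosphite, CCOP(Cl)OCC; hydrogen peroxide, OO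
Why: Copper-catalysed conjugate (1,4-) addition of the vinyl Grignard reagent occurs anti to the C1 substituent of the butenolide and sets C10 trans to C1, and the resulting magnesium enolate is C-phosphinylated by the chlorophosphite and oxidised to the phosphonate (the C11 centre is epimerisable and is removed in step 10).

Step 4
Reactants: 10 diethyl [(3S,4R,5S)-5-(hydroxymethyl)-2-oxo-4-vinyloxolan-3-yl]phosphonate
Product: 11 (2S,3R,4S)-4-(diethoxyphosphoryl)-5-oxo-3-vinyloxolane-2-carboxylic acid
Conditions: TEMPO (10 mol %), PhI(OAc)2 (2.2 equiv), MeCN/H2O (1:1), 25 °C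
Reagents that add atoms: water, O
Why: Nitroxyl/hypervalent-iodine oxidation takes the primary alcohol through the aldehyde hydrate to the carboxylic acid without touching the alkene or the phosphonate.

Step 5
Reactants: 11 (2S,3R,4S)-4-(diethoxyphosphoryl)-5-oxo-3-vinyloxolane-2-carboxylic acid; 5 (R)-[(2,6-dimethylcyclohex-1-en-1-yl)methyl]trimethylsilane
Product: 13 diethyl [(3S,4R,5S)-5-{[(1R,3R)-1,3-dimethyl-2-methylidenecyclohexyl]carbonyl}-2-oxo-4-vinyloxolan-3-yl]phosphonate, via acid chloride 12 (not isolated)
Conditions: (COCl)2, DMF (cat.), CH2Cl2, 0 to 25 °C, evaporate; then 5, TiCl4 (2.2 equiv), CH2Cl2, −78 °C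
Reagents that add atoms: none
Why: Acylative Hosomi–Sakurai reaction (SE2' acylation of the allylsilane) in which the activated acid chloride attacks C3, the β-silyl cation collapses to the exocyclic methylidene, and chair-like axial attack anti to the C7 methyl sets the quaternary C3 with the two ring-A methyls cis.

Step 6
Reactants: 13 diethyl [(3S,4R,5S)-5-{[(1R,3R)-1,3-dimethyl-2-methylidenecyclohexyl]carbonyl}-2-oxo-4-vinyloxolan-3-yl]phosphonate
Product: 14 ring-B-closed tricyclic keto lactone (C2 ketone; C8=C9 alkene; trans-fused C1/C10 lactone; C11 phosphonate)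
Conditions: second-generation Grubbs catalyst (10 mol %), toluene (0.005 M), 80 °C, argon sparge
Reagents that add atoms: none
Why: Ring-closing metathesis in which the catalyst loads at the vinyl group and closes six-membered ring B onto the hindered methylidene intramolecularly with loss of ethene, giving the trisubstituted C8=C9 alkene.

Step 7
Reactants: 14 ring-B-closed tricyclic keto lactone
Product: 15 tricyclic C2 alcohol (C2–OH cis to the angular C3 methyl and trans to the C1 oxygen)
Conditions: NaBH4, MeOH/THF, −20 °C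
Reagents that add atoms: none
Why: Hydride adds to the C2 ketone by axial attack on the face opposite the pseudoaxial angular C3 methyl, giving the equatorial alcohol, while the lactone is shielded as its phosphonate-stabilised enolate (chemoselective ketone reduction).

Step 8
Reactants: 15 tricyclic C2 alcohol; 16 (R)-2-methylbutanoic acid
Product: 17 tricyclic C2 (R)-2-methylbutanoate
Conditions: N,N'-diisopropylcarbodiimide, DMAP (20 mol %), CH2Cl2, 0 to 25 °C
Reagents that add atoms: none
Why: Steglich esterification acylates the only hydroxyl group with the enantiopure acid under conditions that do not epimerise its α-stereocentre.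

Step 9
Reactants: 17 tricyclic C2 (R)-2-methylbutanoate
Product: 20 ten-membered C3-hydroxy C8-ketone carrying the C11 phosphonate, via silyl peroxide 18 (not isolated), via bridged silyl ketal 19 (not isolated)
Conditions: Co(acac)2 (10 mol %), Et3SiH (2 equiv), O2 (1 atm), ClCH2CH2Cl, 25 °C; argon purge; BF3·OEt2 (0.5 equiv), −40 to 0 °C; then aq. citric acid, THF
Reagents that add atoms: dioxygen, O=O
Why: Proposed new method: aerobic hydrosilylperoxidation/silyl-Criegee ring expansion in one flask, in which a cobalt hydride transfers a hydrogen atom to C9 of the only alkene (Markovnikov), the tertiary C8 radical captures O2 and is silylated to peroxide 18, BF3 then complexes the silyloxy oxygen so that the antiperiplanar ring-fusion bond C8–C3 (a tertiary alkyl group, the best migrating group, helped by release of the syn-diaxial methyl strain) shifts from carbon to oxygen with retention at C3 as the O–O bond breaks, silanolate returns to the bridged oxocarbenium ion to give ketal 19 and free BF3, and hydrolysis opens 19 to the ten-membered hydroxy ketone with both new oxygens coming from O2; the closest known reaction types are the Isayama–Mukaiyama silylperoxidation of alkenes and the Criegee rearrangement of decalyl peresters to 6-hydroxycyclodecanone, which have not been merged or run on a silyl peroxide under Lewis-acid catalysis.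

Step 10
Reactants: 20 ten-membered C3-hydroxy C8-ketone carrying the C11 phosphonate
Product: 21 Ineupatorolide A
Conditions: 37% aq. HCHO, K2CO3, THF, 0 to 25 °C
Reagents that add atoms: formaldehyde, C=O
Why: Horner–Wadsworth–Emmons olefination of the α-phosphono lactone with formaldehyde under mild carbonate base installs the exocyclic methylene without epimerising C7 or cleaving the ester.

## Compound list

1 | 2-methylcyclohexanone (racemic) | CC1CCCCC1=O | starting material
2 | cis-2,6-dimethylcyclohexanone (meso, 2R,6S) | C[C@H]1CCC[C@@H](C)C1=O | intermediate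
3 | lithium (R)-2,6-dimethylcyclohex-1-en-1-olate | [Li]OC1=C(C)CCC[C@H]1C | intermediate (not isolated)
4 | diethyl (R)-2,6-dimethylcyclohex-1-en-1-yl phosphate | CCOP(=O)(OCC)OC1=C(C)CCC[C@H]1C | intermediate (not isolated)
5 | (R)-[(2,6-dimethylcyclohex-1-en-1-yl)methyl]trimethylsilane | C[Si](C)(C)CC1=C(C)CCC[C@H]1C | intermediate
6 | (S)-5-(hydroxymethyl)furan-2(5H)-one | O=C1O[C@H](CO)C=C1 | starting material
7 | (S)-5-[(trimethylsilyloxy)methyl]furan-2(5H)-one | O=C1O[C@H](CO[Si](C)(C)C)C=C1 | intermediate (not isolated)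
8 | bromomagnesium enolate of the vinyl 1,4-adduct of 7 (vinyl trans to CH2OSiMe3) | Br[Mg]OC1=C[C@H](C=C)[C@@H](CO[Si](C)(C)C)O1 | intermediate (not isolated)
9 | diethyl [(3S,4R,5S)-2-oxo-5-[(trimethylsilyloxy)methyl]-4-vinyloxolan-3-yl]phosphonite | O=C1O[C@H](CO[Si](C)(C)C)[C@@H](C=C)[C@@H]1P(OCC)OCC | intermediate (not isolated)
10 | diethyl [(3S,4R,5S)-5-(hydroxymethyl)-2-oxo-4-vinyloxolan-3-yl]phosphonate (C3 epimer inconsequential) | O=C1O[C@H](CO)[C@@H](C=C)[C@@H]1P(=O)(OCC)OCC | intermediate
11 | (2S,3R,4S)-4-(diethoxyphosphoryl)-5-oxo-3-vinyloxolane-2-carboxylic acid | O=C1O[C@H](C(=O)O)[C@@H](C=C)[C@@H]1P(=O)(OCC)OCC | intermediate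
12 | (2S,3R,4S)-4-(diethoxyphosphoryl)-5-oxo-3-vinyloxolane-2-carbonyl chloride | O=C1O[C@H](C(=O)Cl)[C@@H](C=C)[C@@H]1P(=O)(OCC)OCC | intermediate (not isolated)
13 | diethyl [(3S,4R,5S)-5-{[(1R,3R)-1,3-dimethyl-2-methylidenecyclohexyl]carbonyl}-2-oxo-4-vinyloxolan-3-yl]phosphonate | O=C1O[C@H](C(=O)[C@]2(C)CCC[C@@H](C)C2=C)[C@@H](C=C)[C@@H]1P(=O)(OCC)OCC | intermediate
14 | tricyclic keto lactone: ring B closed, C2 ketone, C8=C9 alkene, trans-fused C1/C10 lactone (H-1/H-10 anti), C3 and C7 methyls cis, diethyl phosphonate at C11 | O=C1O[C@@H]2C(=O)[C@]3(C)CCC[C@@H](C)C3=C[C@H]2[C@@H]1P(=O)(OCC)OCC | intermediate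
15 | tricyclic C2 alcohol: as 14 with C2–OH cis to the angular C3 methyl and trans to the C1 oxygen | O=C1O[C@@H]2[C@@H](O)[C@]3(C)CCC[C@@H](C)C3=C[C@H]2[C@@H]1P(=O)(OCC)OCC | intermediate
16 | (R)-2-methylbutanoic acid | CC[C@@H](C)C(=O)O | starting material
17 | tricyclic C2 (R)-2-methylbutanoate of 15 | O=C1O[C@@H]2[C@@H](OC(=O)[C@H](C)CC)[C@]3(C)CCC[C@@H](C)C3=C[C@H]2[C@@H]1P(=O)(OCC)OCC | intermediate
18 | C8 triethylsilyl peroxide of 17 (C9 saturated; peroxide trans to the angular methyl, configuration at C8 inconsequential) | O=C1O[C@@H]2[C@@H](OC(=O)[C@H](C)CC)[C@]3(C)CCC[C@@H](C)[C@@]3(OO[Si](CC)(CC)CC)C[C@H]2[C@@H]1P(=O)(OCC)OCC | intermediate (not isolated)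
19 | bridged silyl ketal: C3–O–C8 bridge (11-oxabicyclo[4.4.1]undecane core), triethylsilyloxy at C8 | O=C1O[C@@H]2[C@@H](OC(=O)[C@H](C)CC)[C@]3(C)CCC[C@@H](C)[C@](O3)(O[Si](CC)(CC)CC)C[C@H]2[C@@H]1P(=O)(OCC)OCC | intermediate (not isolated)
20 | ten-membered C3-hydroxy C8-ketone with diethyl phosphonate at C11 (the target with P(O)(OEt)2 and H in place of the methylene) | O=C1O[C@@H]2[C@@H](OC(=O)[C@H](C)CC)[C@@](C)(O)CCC[C@@H](C)C(=O)C[C@H]2[C@@H]1P(=O)(OCC)OCC | intermediate
21 | Ineupatorolide A | C=C1C(=O)O[C@@H]2[C@@H](OC(=O)[C@H](C)CC)[C@@](C)(O)CCC[C@@H](C)C(=O)C[C@@H]12 | target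

## Step count and risks

Total step count: 10. Longest linear sequence: 8 steps (1, 2, 5, 6, 7, 8, 9, 10; the lactone branch 3, 4, 5–10 is equally long).

Steps most likely to fail:

Step 9 (the proposed new ring expansion). The risks are competing migration of the secondary C7 carbon (C3 carries a β-acyloxy group that lowers its migratory aptitude), C–O ionisation of the peroxide, and poor turnover of BF3 in the presence of the phosphonate. The fallback uses known chemistry and sets out from 17. Only the cobalt-catalysed silylperoxidation is run and the silyl peroxide 18 is isolated. HF·pyridine frees the C8 hydroperoxide of 17 F7. This is treated with 4-nitrobenzoyl chloride and pyridine in the classical perester Criegee rearrangement to give the C3–O–C8 bridged ketal 4-nitrobenzoate F8. Hydrolysis in aqueous acetic acid/THF returns to the route at 20.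

Step 5 (acylative union). The risks are low facial selectivity at the new quaternary C3 and decomposition of the α-oxygenated acid chloride under TiCl4. The fallback sets out from 10 and 5 and avoids the acid chloride. Dess–Martin oxidation of 10 gives diethyl [(3S,4R,5S)-5-formyl-2-oxo-4-vinyloxolan-3-yl]phosphonate F5. A BF3·OEt2-mediated Hosomi–Sakurai allylation with 5 gives the homoallylic alcohols diethyl [(3S,4R,5S)-5-{[(1R,3R)-1,3-dimethyl-2-methylidenecyclohexyl](hydroxy)methyl}-2-oxo-4-vinyloxolan-3-yl]phosphonate F6 as a mixture of C2 epimers. A second Dess–Martin oxidation converges on 13. This fallback answers the reactivity risk; it does not by itself improve the facial selectivity at C3.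

Step 3 (one-flask 1,4-addition and C-phosphinylation). The risks are O- rather than C-attack on phosphorus, 1,2-addition, and loss of trans selectivity. The fallback sets out from 6 and uses a protecting group and a Michaelis–Arbuzov reaction. TBSCl/imidazole gives (S)-5-{[(tert-butyldimethylsilyl)oxy]methyl}furan-2(5H)-one F1. (CH2=CH)2CuLi in THF at −78 °C gives (4R,5S)-5-{[(tert-butyldimethylsilyl)oxy]methyl}-4-vinyldihydrofuran-2(3H)-one F2. Enolisation with LiN(i-Pr)2 and bromination with CBr4 give (4R,5S)-3-bromo-5-{[(tert-butyldimethylsilyl)oxy]methyl}-4-vinyldihydrofuran-2(3H)-one F3. Heating with P(OEt)3 at 130 °C gives diethyl [(3S,4R,5S)-5-{[(tert-butyldimethylsilyl)oxy]methyl}-2-oxo-4-vinyloxolan-3-yl]phosphonate F4. Aqueous HCl in THF removes the silyl group and returns to the route at 10.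

## Further compounds

F1 | step 3 | (S)-5-{[(tert-butyldimethylsilyl)oxy]methyl}furan-2(5H)-one | O=C1O[C@H](CO[Si](C)(C)C(C)(C)C)C=C1
F2 | step 3 | (4R,5S)-5-{[(tert-butyldimethylsilyl)oxy]methyl}-4-vinyldihydrofuran-2(3H)-one | O=C1O[C@H](CO[Si](C)(C)C(C)(C)C)[C@@H](C=C)C1
F3 | step 3 | (4R,5S)-3-bromo-5-{[(tert-butyldimethylsilyl)oxy]methyl}-4-vinyldihydrofuran-2(3H)-one (C3 epimers) | O=C1O[C@H](CO[Si](C)(C)C(C)(C)C)[C@@H](C=C)C1Br
F4 | step 3 | diethyl [(3S,4R,5S)-5-{[(tert-butyldimethylsilyl)oxy]methyl}-2-oxo-4-vinyloxolan-3-yl]phosphonate | O=C1O[C@H](CO[Si](C)(C)C(C)(C)C)[C@@H](C=C)[C@@H]1P(=O)(OCC)OCC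
F5 | step 5 | diethyl [(3S,4R,5S)-5-formyl-2-oxo-4-vinyloxolan-3-yl]phosphonate | O=C1O[C@H](C=O)[C@@H](C=C)[C@@H]1P(=O)(OCC)OCC
F6 | step 5 | diethyl [(3S,4R,5S)-5-{[(1R,3R)-1,3-dimethyl-2-methylidenecyclohexyl](hydroxy)methyl}-2-oxo-4-vinyloxolan-3-yl]phosphonate (C2 epimers) | O=C1O[C@H](C(O)[C@]2(C)CCC[C@@H](C)C2=C)[C@@H](C=C)[C@@H]1P(=O)(OCC)OCC
F7 | step 9 | C8 hydroperoxide of 17 (C9 saturated) | O=C1O[C@@H]2[C@@H](OC(=O)[C@H](C)CC)[C@]3(C)CCC[C@@H](C)[C@@]3(OO)C[C@H]2[C@@H]1P(=O)(OCC)OCC
F8 | step 9 | C3–O–C8 bridged ketal 4-nitrobenzoate | O=C1O[C@@H]2[C@@H](OC(=O)[C@H](C)CC)[C@]3(C)CCC[C@@H](C)[C@](O3)(OC(=O)c4ccc(cc4)[N+](=O)[O-])C[C@H]2[C@@H]1P(=O)(OCC)OCC
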